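**Retrosynthetic overview** (eudesmane numbering: ring A = C1–C5 and C10, ring B = C5–C10, C14 = angular CH3, C15 = CH2O on C4, C11–C13 = acrylate on C7)

1. The C15–O ester bond is cut last (Mitsunobu with (Z)-p-coumaric acid); the acrylate is unmasked from a malonate; C15 comes from a C4 ketone through its C3=C4 enol triflate.
2. Key disconnection C9–C10: the trans-decalone arises from a monocyclic 2-alkyl-3-methylcyclohex-2-enone by 6-endo radical conjugate cyclization of a primary C9 radical.
3. Enabling feature: in ring A, C10 (the carbon bearing C14) is the β-carbon of an enone whose carbonyl is C4 (the carbon that must later carry C15) and whose α-carbon C5 carries the chain C6–C7–C8–C9. The single stereocentre C7 is relayed to the quaternary C10 and to C5 in this one event.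
4. C7 is set by an organocatalytic Michael addition of dimethyl malonate to an enal made by cross-metathesis of 2-allyl-3-methylcyclohexenone (from Hagemann's ester).
5. Ring order: ring A is bought; ring B is closed in the key step.

Key step: step 7

Assumption: the sense of induction of the diarylprolinol silyl ether catalyst with this aliphatic enal is taken from the usual face-shielding model of its E, s-trans iminium ion.

**Route**

Step 1
Reactants: 1 ethyl 2-methyl-4-oxocyclohex-2-ene-1-carboxylate (Hagemann's ester, racemic); 2 allyl bromide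
Product: 3 ethyl 2-methyl-4-oxo-3-(prop-2-en-1-yl)cyclohex-2-ene-1-carboxylate (racemic)
Conditions: NaOEt, EtOH, 0 to 78 °C
Reagents that add atoms: allyl bromide 2, C=CCBr
Why: Alkylation of the extended enolate of this vinylogous β-keto ester is known to occur at C3 (the carbon α to the ketone), so the allyl group should enter next to the carbonyl with the alkene returning to conjugation; the racemic centre at C1 is destroyed in step 2.

Step 2
Reactants: 3 ethyl 2-methyl-4-oxo-3-(prop-2-en-1-yl)cyclohex-2-ene-1-carboxylate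
Product: 5 3-methyl-2-(prop-2-en-1-yl)cyclohex-2-en-1-one, via carboxylic acid 4 (not isolated)
Conditions: KOH, EtOH/H2O, 80 °C; then aq. HCl, 80 °C
Reagents that add atoms: none
Why: Saponification followed by decarboxylation of the vinylogous β-keto acid is the classical route from alkylated Hagemann's esters to 2-alkyl-3-methylcyclohex-2-enones; no stereocentre is formed.

Step 3
Reactants: 5 3-methyl-2-(prop-2-en-1-yl)cyclohex-2-en-1-one; 6 (E)-but-2-enal (crotonaldehyde)
Product: 7 (2E)-4-(2-methyl-6-oxocyclohex-1-en-1-yl)but-2-enal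
Conditions: second-generation Hoveyda–Grubbs catalyst RuCl2(H2IMes)(=CH-C6H4-2-OiPr) (3 mol %), crotonaldehyde (5 equiv), CH2Cl2, 40 °C
Reagents that add atoms: (E)-but-2-enal 6, C/C=C/C=O
Why: Olefin cross-metathesis between a terminal alkene and an electron-poor enal partner should be E-selective and is driven by loss of propene, while the tetrasubstituted ring alkene cannot enter the catalytic cycle.

Step 4
Reactants: 7 (2E)-4-(2-methyl-6-oxocyclohex-1-en-1-yl)but-2-enal; 8 dimethyl malonate
Product: 9 dimethyl 2-[(2S)-1-(2-methyl-6-oxocyclohex-1-en-1-yl)-4-oxobutan-2-yl]propanedioate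
Conditions: (R)-2-{bis[3,5-bis(trifluoromethyl)phenyl][(trimethylsilyl)oxy]methyl}pyrrolidine (10 mol %), dimethyl malonate (3 equiv), EtOH, 0 °C
Reagents that add atoms: dimethyl malonate 8, COC(=O)CC(=O)OC
Why: Iminium-ion organocatalysis (asymmetric Michael addition of malonates to enals): the diaryl(silyloxy)methyl group shields one face of the E, s-trans iminium ion, so the malonate should add to C7 from the open face and set it as S (the spatial arrangement of C7 in the target), and the tetrasubstituted ring enone is not an acceptor.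

Step 5
Reactants: 9 dimethyl 2-[(2S)-1-(2-methyl-6-oxocyclohex-1-en-1-yl)-4-oxobutan-2-yl]propanedioate
Product: 10 dimethyl 2-[(2S)-4-hydroxy-1-(2-methyl-6-oxocyclohex-1-en-1-yl)butan-2-yl]propanedioate
Conditions: NaBH4, MeOH, −40 °C; aq. NH4Cl
Reagents that add atoms: none
Why: Borohydride reduction at low temperature is chemoselective for the aldehyde over the hindered conjugated ketone and the esters, and the alcohol is iodinated at once to forestall lactonisation onto the malonate.

Step 6
Reactants: 10 dimethyl 2-[(2S)-4-hydroxy-1-(2-methyl-6-oxocyclohex-1-en-1-yl)butan-2-yl]propanedioate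
Product: 11 dimethyl 2-[(2S)-4-iodo-1-(2-methyl-6-oxocyclohex-1-en-1-yl)butan-2-yl]propanedioate
Conditions: I2, PPh3, imidazole, CH2Cl2, 0 to 23 °C
Reagents that add atoms: iodine, II
Why: Appel-type iodination (iodophosphonium activation, SN2 displacement by iodide) converts the primary alcohol into the iodide under neutral conditions without touching C7.

Step 7
Reactants: 11 dimethyl 2-[(2S)-4-iodo-1-(2-methyl-6-oxocyclohex-1-en-1-yl)butan-2-yl]propanedioate
Product: 12 dimethyl 2-[(2R,4aR,8aR)-4a-methyl-8-oxodecahydronaphthalen-2-yl]propanedioate (trans-fused; 5α-H, 10β-CH3, 7β side chain in eudesmane terms)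
Conditions: (Me3Si)3SiH (1.2 equiv), AIBN (0.2 equiv), PhMe, 85 °C, syringe-pump addition, 0.005 M
Reagents that add atoms: none
Why: Iodine abstraction by the silyl radical gives the primary C9 radical, which adds to C10, the β-carbon of the C4(=O)–C5=C10 enone, and the resulting C5 enoxyl radical takes a hydrogen atom from the silane to carry the chain. The closest known reaction type is the tin- or silane-mediated 6-endo radical conjugate (Giese-type) cyclization of 2-(ω-haloalkyl)cycloalk-2-enones to fused bicyclic ketones. Ring B closes in the 6-endo-trig mode, because attack at the α-carbon C5 (5-exo) is polarity-mismatched for a nucleophilic alkyl radical and would give an unstabilized radical, and slow addition of the silane at high dilution keeps premature reduction of the C9 radical behind the cyclization. C10 is controlled by C7 through a chair-like transition state in which ring A forces the C10 methyl axial on the forming ring and the bulky malonyl group on C7 sits equatorial, which places the side chain and the angular methyl cis (7β,10β). C5 is controlled by the new quaternary centre, hydrogen being delivered to the enoxyl radical anti to the axial angular methyl to give the trans fusion, and because C5 is α to the C4 ketone any cis-fused material can be equilibrated with mild base toward the thermodynamically preferred trans-decalone. The malonate is carried as an inert, bulky precursor of the acrylate because a free acrylate would compete as a radical acceptor.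

Step 8
Reactants: 12 dimethyl 2-[(2R,4aR,8aR)-4a-methyl-8-oxodecahydronaphthalen-2-yl]propanedioate
Product: 13 dimethyl 2-[(2R,4aS,8aR)-4a-methyl-8-{[(trifluoromethyl)sulfonyl]oxy}-1,2,3,4,4a,5,6,8a-octahydronaphthalen-2-yl]propanedioate
Conditions: KN(SiMe3)2 (2.2 equiv), THF, −78 °C (ketone added to base); PhNTf2, −78 to 0 °C; aq. NH4Cl
Reagents that add atoms: N-phenylbis(trifluoromethanesulfonimide), O=S(=O)(N(c1ccccc1)S(=O)(=O)C(F)(F)F)C(F)(F)F
Why: Kinetic deprotonation by the bulky amide (the first equivalent is consumed by the malonate C–H) takes place at the C3 methylene and not at the hindered C5 methine, and O-sulfonylation of this enolate gives the C3=C4 enol triflate while C5 stays untouched.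

Step 9
Reactants: 13 dimethyl 2-[(2R,4aS,8aR)-4a-methyl-8-{[(trifluoromethyl)sulfonyl]oxy}-1,2,3,4,4a,5,6,8a-octahydronaphthalen-2-yl]propanedioate; 14 (tributylstannyl)methanol
Product: 15 dimethyl 2-[(2R,4aS,8aR)-8-(hydroxymethyl)-4a-methyl-1,2,3,4,4a,5,6,8a-octahydronaphthalen-2-yl]propanedioate
Conditions: Pd(PPh3)4 (5 mol %), LiCl (3 equiv), 1,4-dioxane, 100 °C
Reagents that add atoms: (tributylstannyl)methanol 14, CCCC[Sn](CCCC)(CCCC)CO
Why: Stille cross-coupling (oxidative addition of the enol triflate to zerovalent palladium, transfer of the hydroxymethyl group from tin, reductive elimination) installs C15 on C4 with the alkene fixed at C3=C4.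

Step 10
Reactants: 15 dimethyl 2-[(2R,4aS,8aR)-8-(hydroxymethyl)-4a-methyl-1,2,3,4,4a,5,6,8a-octahydronaphthalen-2-yl]propanedioate
Product: 16 2-[(2R,4aS,8aR)-8-(hydroxymethyl)-4a-methyl-1,2,3,4,4a,5,6,8a-octahydronaphthalen-2-yl]-3-methoxy-3-oxopropanoic acid (both epimers at the malonyl carbon)
Conditions: KOH (1.05 equiv), THF/MeOH/H2O, 0 °C; then aq. HCl to pH 3
Reagents that add atoms: potassium hydroxide, [K+].[OH-]
Why: Monosaponification of a dialkyl malonate with one equivalent of hydroxide at low temperature stops at the half-ester because the carboxylate deactivates the second ester; the new centre at the malonyl carbon is inconsequential.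

Step 11
Reactants: 16 2-[(2R,4aS,8aR)-8-(hydroxymethyl)-4a-methyl-1,2,3,4,4a,5,6,8a-octahydronaphthalen-2-yl]-3-methoxy-3-oxopropanoic acid; 17 formaldehyde (as paraformaldehyde)
Product: 19 methyl 2-[(2R,4aR,8aR)-8-(hydroxymethyl)-4a-methyl-1,2,3,4,4a,5,6,8a-octahydronaphthalen-2-yl]prop-2-enoate, via Mannich base 18 (not isolated)
Conditions: (CH2O)n, Et2NH, EtOAc, 75 °C
Reagents that add atoms: formaldehyde 17, C=O
Why: Mannich reaction of the malonic half-ester with formaldehyde and the secondary amine, followed by decarboxylative elimination of the amine, is the standard route to α-substituted acrylates and leaves C7 untouched.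

Step 12
Reactants: 20 4-[(tert-butyldimethylsilyl)oxy]benzaldehyde; 21 methyl 2-[bis(2,2,2-trifluoroethoxy)phosphoryl]acetate
Product: 22 methyl (2Z)-3-{4-[(tert-butyldimethylsilyl)oxy]phenyl}prop-2-enoate
Conditions: KN(SiMe3)2, 18-crown-6, THF, −78 °C
Reagents that add atoms: methyl 2-[bis(2,2,2-trifluoroethoxy)phosphoryl]acetate 21, COC(=O)CP(=O)(OCC(F)(F)F)OCC(F)(F)F
Why: Still–Gennari olefination: the electron-poor bis(trifluoroethyl) phosphonate under dissociating conditions collapses kinetically to the Z-enoate with aromatic aldehydes.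

Step 13
Reactants: 22 methyl (2Z)-3-{4-[(tert-butyldimethylsilyl)oxy]phenyl}prop-2-enoate
Product: 23 (2Z)-3-(4-hydroxyphenyl)prop-2-enoic acid ((Z)-p-coumaric acid)
Conditions: LiOH, THF/MeOH/H2O, 23 °C, dark; then aq. HCl
Reagents that add atoms: lithium hydroxide, [Li+].[OH-]
Why: Hydroxide hydrolyses the methyl ester and also cleaves the aryl silyl ether, and in the dark the Z-alkene should not isomerise.

Step 14
Reactants: 19 methyl 2-[(2R,4aR,8aR)-8-(hydroxymethyl)-4a-methyl-1,2,3,4,4a,5,6,8a-octahydronaphthalen-2-yl]prop-2-enoate; 23 (2Z)-3-(4-hydroxyphenyl)prop-2-enoic acid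
Product: 24 methyl 2-[(2R,4aR,8aR)-8-({[(2Z)-3-(4-hydroxyphenyl)prop-2-enoyl]oxy}methyl)-4a-methyl-1,2,3,4,4a,5,6,8a-octahydronaphthalen-2-yl]prop-2-enoate (CNP0161949.2)
Conditions: PPh3, DIAD, THF, 0 °C, dark
Reagents that add atoms: (2Z)-3-(4-hydroxyphenyl)prop-2-enoic acid 23, O=C(O)/C=C\c1ccc(O)cc1
Why: Mitsunobu esterification: the primary allylic alcohol is activated as its alkoxyphosphonium ion and displaced in SN2 fashion by the carboxylate, which is far more acidic than the phenol and should react chemoselectively; no stereocentre is involved and the Z-alkene is protected by working cold and in the dark.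

**Compound list**

1 | ethyl 2-methyl-4-oxocyclohex-2-ene-1-carboxylate (Hagemann's ester, racemic) | CCOC(=O)C1CCC(=O)C=C1C | starting material
2 | allyl bromide | C=CCBr | starting material
3 | ethyl 2-methyl-4-oxo-3-(prop-2-en-1-yl)cyclohex-2-ene-1-carboxylate (racemic) | CCOC(=O)C1CCC(=O)C(CC=C)=C1C | intermediate
4 | 2-methyl-4-oxo-3-(prop-2-en-1-yl)cyclohex-2-ene-1-carboxylic acid (racemic) | OC(=O)C1CCC(=O)C(CC=C)=C1C | intermediate
5 | 3-methyl-2-(prop-2-en-1-yl)cyclohex-2-en-1-one | C=CCC1=C(C)CCCC1=O | intermediate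
6 | (E)-but-2-enal | C/C=C/C=O | starting material
7 | (2E)-4-(2-methyl-6-oxocyclohex-1-en-1-yl)but-2-enal | O=C/C=C/CC1=C(C)CCCC1=O | intermediate
8 | dimethyl malonate | COC(=O)CC(=O)OC | starting material
9 | dimethyl 2-[(2S)-1-(2-methyl-6-oxocyclohex-1-en-1-yl)-4-oxobutan-2-yl]propanedioate | O=CC[C@H](CC1=C(C)CCCC1=O)C(C(=O)OC)C(=O)OC | intermediate
10 | dimethyl 2-[(2S)-4-hydroxy-1-(2-methyl-6-oxocyclohex-1-en-1-yl)butan-2-yl]propanedioate | OCC[C@H](CC1=C(C)CCCC1=O)C(C(=O)OC)C(=O)OC | intermediate
11 | dimethyl 2-[(2S)-4-iodo-1-(2-methyl-6-oxocyclohex-1-en-1-yl)butan-2-yl]propanedioate | ICC[C@H](CC1=C(C)CCCC1=O)C(C(=O)OC)C(=O)OC | intermediate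
12 | dimethyl 2-[(2R,4aR,8aR)-4a-methyl-8-oxodecahydronaphthalen-2-yl]propanedioate (trans-fused) | COC(=O)C(C(=O)OC)[C@@H]1CC[C@@]2(C)CCCC(=O)[C@@H]2C1 | intermediate
13 | dimethyl 2-[(2R,4aS,8aR)-4a-methyl-8-{[(trifluoromethyl)sulfonyl]oxy}-1,2,3,4,4a,5,6,8a-octahydronaphthalen-2-yl]propanedioate | COC(=O)C(C(=O)OC)[C@@H]1CC[C@@]2(C)CCC=C(OS(=O)(=O)C(F)(F)F)[C@@H]2C1 | intermediate
14 | (tributylstannyl)methanol | CCCC[Sn](CCCC)(CCCC)CO | starting material
15 | dimethyl 2-[(2R,4aS,8aR)-8-(hydroxymethyl)-4a-methyl-1,2,3,4,4a,5,6,8a-octahydronaphthalen-2-yl]propanedioate | COC(=O)C(C(=O)OC)[C@@H]1CC[C@@]2(C)CCC=C(CO)[C@@H]2C1 | intermediate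
16 | 2-[(2R,4aS,8aR)-8-(hydroxymethyl)-4a-methyl-1,2,3,4,4a,5,6,8a-octahydronaphthalen-2-yl]-3-methoxy-3-oxopropanoic acid (epimers at the malonyl carbon) | COC(=O)C(C(=O)O)[C@@H]1CC[C@@]2(C)CCC=C(CO)[C@@H]2C1 | intermediate
17 | formaldehyde (used as paraformaldehyde) | C=O | starting material
18 | 2-[(diethylamino)methyl]-2-[(2R,4aR,8aR)-8-(hydroxymethyl)-4a-methyl-1,2,3,4,4a,5,6,8a-octahydronaphthalen-2-yl]-3-methoxy-3-oxopropanoic acid (Mannich base, epimers at the malonyl carbon) | CCN(CC)CC(C(=O)O)(C(=O)OC)[C@@H]1CC[C@@]2(C)CCC=C(CO)[C@@H]2C1 | intermediate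
19 | methyl 2-[(2R,4aR,8aR)-8-(hydroxymethyl)-4a-methyl-1,2,3,4,4a,5,6,8a-octahydronaphthalen-2-yl]prop-2-enoate | C=C(C(=O)OC)[C@@H]1CC[C@@]2(C)CCC=C(CO)[C@@H]2C1 | intermediate
20 | 4-[(tert-butyldimethylsilyl)oxy]benzaldehyde | CC(C)(C)[Si](C)(C)Oc1ccc(C=O)cc1 | starting material
21 | methyl 2-[bis(2,2,2-trifluoroethoxy)phosphoryl]acetate | COC(=O)CP(=O)(OCC(F)(F)F)OCC(F)(F)F | starting material
22 | methyl (2Z)-3-{4-[(tert-butyldimethylsilyl)oxy]phenyl}prop-2-enoate | COC(=O)/C=C\c1ccc(O[Si](C)(C)C(C)(C)C)cc1 | intermediate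
23 | (2Z)-3-(4-hydroxyphenyl)prop-2-enoic acid | O=C(O)/C=C\c1ccc(O)cc1 | intermediate
24 | methyl 2-[(2R,4aR,8aR)-8-({[(2Z)-3-(4-hydroxyphenyl)prop-2-enoyl]oxy}methyl)-4a-methyl-1,2,3,4,4a,5,6,8a-octahydronaphthalen-2-yl]prop-2-enoate | C=C(C(=O)OC)[C@@H]1CC[C@@]2(C)CCC=C(COC(=O)/C=C\c3ccc(O)cc3)[C@@H]2C1 | target

**Step count and risks**

Total step count: 14. Longest linear sequence: 12 (steps 1 to 11 and 14).

Steps most likely to fail:

1. Step 7. What may go wrong: hydrogen transfer to the primary C9 radical may outrun the slow 6-endo addition to the fully substituted β-carbon, the relay from C7 to C10 may be incomplete, and hydrogen delivery at C5 may not be face-selective. The fallback closes the same bond by a reversible polar Michael reaction under thermodynamic control. It sets out from 11: displacement of iodide with NaNO2 (phloroglucinol, DMF, 23 °C) should give the primary nitroalkane F1. DBU in MeCN should then close ring B by 6-endo addition of the nitronate to C10, and equilibration should favour the trans-fused nitro ketone F2 with the C7 side chain equatorial. Radical denitration (Bu3SnH, AIBN, PhMe, 110 °C) comes back to the route at 12.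

2. Step 4. What may go wrong: amine-induced γ-deprotonation at the doubly allylic C6 position (dienamine formation and migration of the alkene toward the ring) and erosion of enantioselectivity. The fallback sets C7 by metal-catalysed allylic substitution and sets out from 5. Cross-metathesis with (Z)-but-2-ene-1,4-diyl dimethyl dicarbonate (second-generation Hoveyda–Grubbs catalyst, CH2Cl2, 40 °C) should give the allylic carbonate F3. Iridium-catalysed asymmetric allylic alkylation with dimethyl malonate 8 ([Ir(cod)Cl]2, chiral phosphoramidite ligand of the enantiomer that gives the S product, THF) should give the branched vinyl malonate F4. Rhodium-catalysed anti-Markovnikov hydroboration of the vinyl group (RhCl(PPh3)3, catecholborane, THF; then NaBO3), which spares the ketone, comes back to the route at 10.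

3. Step 14. What may go wrong: Z-to-E isomerisation of the coumarate through reversible conjugate addition of the phosphine, or competing alkylation of the phenol. The fallback builds the Z-alkene on the substrate and sets out from 19. Acylation with 2-(diphenoxyphosphoryl)acetic acid (EDC, DMAP, CH2Cl2) should give the phosphonoacetate F5. A Z-selective Horner–Wadsworth–Emmons reaction of this diaryl phosphonate with aldehyde 20 (NaH, THF, −78 °C) should give the silyl-protected Z-cinnamate F6. Desilylation (TBAF, AcOH, THF, 0 °C) comes back to the route at 24.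

**Further compounds**

F1 | step 7 | dimethyl 2-[(2S)-1-(2-methyl-6-oxocyclohex-1-en-1-yl)-4-nitrobutan-2-yl]propanedioate | [O-][N+](=O)CC[C@H](CC1=C(C)CCCC1=O)C(C(=O)OC)C(=O)OC
F2 | step 7 | 9-nitro derivative of 12 (eudesmane numbering: nitro on the ring B carbon next to C10, both C9 epimers, other centres as in 12) | COC(=O)C(C(=O)OC)[C@@H]1CC([N+](=O)[O-])[C@@]2(C)CCCC(=O)[C@@H]2C1
F3 | step 4 | methyl (2E)-4-(2-methyl-6-oxocyclohex-1-en-1-yl)but-2-en-1-yl carbonate | COC(=O)OC/C=C/CC1=C(C)CCCC1=O
F4 | step 4 | dimethyl 2-[(2S)-1-(2-methyl-6-oxocyclohex-1-en-1-yl)but-3-en-2-yl]propanedioate | C=C[C@H](CC1=C(C)CCCC1=O)C(C(=O)OC)C(=O)OC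
F5 | step 14 | methyl 2-[(2R,4aR,8aR)-8-({[2-(diphenoxyphosphoryl)acetyl]oxy}methyl)-4a-methyl-1,2,3,4,4a,5,6,8a-octahydronaphthalen-2-yl]prop-2-enoate | C=C(C(=O)OC)[C@@H]1CC[C@@]2(C)CCC=C(COC(=O)CP(=O)(Oc3ccccc3)Oc3ccccc3)[C@@H]2C1
F6 | step 14 | methyl 2-[(2R,4aR,8aR)-8-({[(2Z)-3-{4-[(tert-butyldimethylsilyl)oxy]phenyl}prop-2-enoyl]oxy}methyl)-4a-methyl-1,2,3,4,4a,5,6,8a-octahydronaphthalen-2-yl]prop-2-enoate | C=C(C(=O)OC)[C@@H]1CC[C@@]2(C)CCC=C(COC(=O)/C=C\c3ccc(O[Si](C)(C)C(C)(C)C)cc3)[C@@H]2C1
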